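**The ratio.** The ratio of 9.11 between two rate constants, that of the loading step (starting material + free catalyst) over that of the burning step (starting material + target), runs through this whole reckoning.

the same everywhere: starting material 20 mM; partner 14.0 mM; free catalyst 1.3 mM
- violet: second substrate 10.0 mM; a single well-mixed tank run continuously and read at steady state, 1.5 h in it on average
- green: second substrate 10.0 mM; a closed flask charged with all of it at once and left for 1.5 h; time 1.5 h
- blue: second substrate 10.0 mM (fed, over 1.50 h); a stirred flask in which second substrate is dosed at a steady rate over 1.50 h without added volume, worked up at 1.5 h; time 1.5 h
- amber: second substrate 10.0 mM; a tube with plug flow, the mixed feed as stated, residence time 1.5 h; time 1.5 h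

    starting material + free catalyst ⇌ catalyst intermediate A (K1 = 80.7 M⁻¹, k1 = 12.3 M⁻¹ min⁻¹)
    partner + catalyst intermediate A ⇌ free catalyst + target (K2 = 42, k2 = 80.8 M⁻¹ min⁻¹)
    second substrate + free catalyst ⇌ catalyst intermediate B (K3 = 85.8 M⁻¹, k3 = 8.87 M⁻¹ min⁻¹)
    partner + catalyst intermediate B → free catalyst + second product (k4 = 4.04 M⁻¹ min⁻¹)
    partner → decomposed reagent (k5 = 0.00226 min⁻¹)
    starting material + target → side product (k6 = 1.35 M⁻¹ min⁻¹)

- the set-up with the highest amount of target at the outlet or at the end, in percent of the starting material put in ("none" if the first two lie within 2 percentage points) (violet / green / blue / amber / none)
- amount of target at the outlet or at the end, in percent of the starting material put in, violet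
- amount of target at the outlet or at the end, in percent of the starting material put in, green
- amount of target at the outlet or at the end, in percent of the starting material put in, blue
- amount of target at the outlet or at the end, in percent of the starting material put in, amber

- percentages count the starting material that a species holds: one side product counts as two
- the stated concentrations are those of everything mixed, before any reaction; amounts are the same in each set-up
- the feed brings no volume worth counting
- run time (green): 1.5 h

**Free catalyst.** Take green first. Partner is the limiting reagent, with 14.0 mM against 20 mM of starting material. Second substrate holds part of the catalyst, and since 0.86 is its equilibrium constant times its charge, I take 0.700 mM as free. Catalyst intermediate A falls back at 0.152 min⁻¹, or meets partner, at half charge, at 0.566 min⁻¹, so 78.8% passes on.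

**Partner's ledger.** Suppose partner averages half its charge and starting material 0.7 of its own. Decomposition then takes 1.42 mM, and catalyst intermediate B takes 1.53 mM. The road to target takes 8.54 mM, the biggest entry. The books close with 2.51 mM of partner unspent, and at that level 57.1% of catalyst intermediate A passes on.

**Target's ceiling.** Target is made in proportion to c(starting material) times c(free catalyst), and burnt in proportion to c(starting material) times c(target). Starting material stands on both sides and cancels. So I carry the ceiling ratio 4.90, the millimoles of target at which making equals burning, per millimole of catalyst charged, before the passing share is applied. Target's half-life against burning, 0.611 h, is shorter than the run, so I take target to stand at its ceiling, here 3.64 mM.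

**My reckoning.** That gives 18.2% for green, and 18.2% for amber, whose every slice is a closed flask. In violet, outflow also removes target, and with starting material at half charge the ceiling keeps 54.9%, so 9.98%. In blue, I count half the second substrate, the part of the dose that has arrived halfway through, and get 23.6%. Best: blue.

**The forecast.** It gives 13.3% for violet, 19.3% for green, 21.3% for blue and 19.2% for amber, and picks blue, on the ground that “Dosing the second substrate frees catalyst early”. Its blue lead over green is 2 percentage points, narrower than mine.

**What stands.** The runs give 13.6% in violet, 19.5% in green, 19.5% in amber and 22.6% in blue, so blue leads green by 3.1 points; a lead under 2 points counts as none, and the forecast's choice then fails. In blue, target's half-life by burning reads 0.60 h at 0.408 h, shorter than the 1.5 h run. With green's 24% of partner left at the end, the ceiling ratio 4.90 gives 20.3%. In the blue neighbour with 0.52 mM of free catalyst and 47% of partner left, it gives 9.90%, and that flask holds 10.8%.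

The rate constants stand for no real mixture, and the outcome is calculated.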